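**Strategy.** Ring B is built, not substituted. Its C1'–C6' and C4'–C5' bonds are disconnected so that C1' (benzofuranyl), C2' (prenyl), C3' (oxygen) and C4'–H come from C6, C5, C4 and C3 of a 4-acetoxy-2-pyranone, and C5' (oxygen) and C6' (prenyl) from a siloxyalkyne. One thermal operation, (4+2) cycloaddition then loss of CO2, should deliver the pentasubstituted benzene. It exploits the 1,3-relationship of O3' and O5' around C4'–H and the two prenyl groups flanking the biaryl carbon C1'. The precursor is a 6-(6-silyloxybenzofuran-2-yl)-5-prenyl-4-acetoxy-2-pyranone, assembled from an acetoacetate dianion, plus a prenyl-bearing triisopropylsiloxyalkyne.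

Key step: step 7

Assumption: methyl 6-hydroxybenzofuran-2-carboxylate is taken as a purchasable building block.
Remark: the target has no stereocentre; phenols and enols next to a prenyl group cyclise to chromans under acid, so every work-up is kept neutral to mildly basic.

**Step 1**
Reactants: 1 methyl acetoacetate; 2 prenyl bromide (1-bromo-3-methylbut-2-ene)
Product: 4 methyl 7-methyl-3-oxooct-6-enoate, via acetoacetate dianion 3 (not isolated)
Conditions: NaH, THF, 0 °C; n-BuLi, 0 °C; 2, 0 °C → rt; aq. NH4Cl
Reagents that add atoms: none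
Why: γ-alkylation of a β-ketoester dianion, in which the more basic terminal carbanion should displace the primary allylic bromide (SN2) and leave the α-position untouched.

**Step 2**
Reactants: 5 methyl 6-hydroxybenzofuran-2-carboxylate
Product: 6 methyl 6-(triisopropylsilyloxy)benzofuran-2-carboxylate
Conditions: TIPSCl, imidazole, DMF, rt
Reagents that add atoms: triisopropylsilyl chloride CC(C)[Si](Cl)(C(C)C)C(C)C
Why: standard O-silylation of a phenol, giving an aryl silyl ether robust enough for the enolate chemistry that follows while the ester is not affected.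

**Step 3**
Reactants: 4 methyl 7-methyl-3-oxooct-6-enoate (2.2 equiv); 6 methyl 6-(triisopropylsilyloxy)benzofuran-2-carboxylate
Product: 9 4-hydroxy-5-(3-methylbut-2-enyl)-6-[6-(triisopropylsilyloxy)benzofuran-2-yl]-2H-pyran-2-one, via ketoester dianion 7 (not isolated), via diketoester 8 (not isolated)
Conditions: LiN(iPr)2 (4.4 equiv), THF, −78 → 0 °C; 6, −78 → 0 °C; AcOH; solvent switch; DBU, PhMe, 80 °C
Reagents that add atoms: none
Why: Claisen-type γ-acylation of the β-ketoester dianion by the non-enolisable aryl ester (excess dianion absorbs the proton of the more acidic tricarbonyl product), followed by DBU-mediated enol lactonisation (6-exo-trig acyl substitution) of the 3,5-diketoester to the 4-hydroxy-2-pyranone.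

**Step 4**
Reactants: 9 4-hydroxy-5-(3-methylbut-2-enyl)-6-[6-(triisopropylsilyloxy)benzofuran-2-yl]-2H-pyran-2-one
Product: 10 4-acetoxy-5-(3-methylbut-2-enyl)-6-[6-(triisopropylsilyloxy)benzofuran-2-yl]-2H-pyran-2-one
Conditions: Ac2O, Et3N, CH2Cl2, 0 °C
Reagents that add atoms: acetic anhydride CC(=O)OC(C)=O
Why: O-acetylation of the acidic vinylogous acid at O4, run cold and without a nucleophilic catalyst so that the acetyl group should not migrate to C3.

**Step 5**
Reactants: 11 4-methylpent-3-enoic acid
Product: 12 ethyl 4-methylpent-3-enoate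
Conditions: EtI, K2CO3, DMF, rt
Reagents that add atoms: iodoethane CCI
Why: carboxylate O-alkylation (SN2), chosen over acid-catalysed esterification because acid would lactonise the β,γ-unsaturated acid or move its alkene.

**Step 6**
Reactants: 12 ethyl 4-methylpent-3-enoate
Product: 15 triisopropyl(5-methylhex-4-en-1-ynyloxy)silane, via dibromoketone enolate 13 (not isolated), via lithium ynolate 14 (not isolated)
Conditions: CH2Br2, lithium 2,2,6,6-tetramethylpiperidide (2.2 equiv), THF, −78 °C; n-BuLi, −78 → 0 °C; TIPSCl, −78 °C → rt
Reagents that add atoms: dibromomethane BrCBr; triisopropylsilyl chloride CC(C)[Si](Cl)(C(C)C)C(C)C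
Why: Kowalski ester homologation, in which LiCHBr2 adds to the ester, bromine–lithium exchange on the dibromo enolate triggers the 1,2-shift to the ynolate, and the bulky silyl chloride should trap it on oxygen.

**Step 7**
Reactants: 10 4-acetoxy-5-(3-methylbut-2-enyl)-6-[6-(triisopropylsilyloxy)benzofuran-2-yl]-2H-pyran-2-one; 15 triisopropyl(5-methylhex-4-en-1-ynyloxy)silane (3 equiv)
Product: 17 mulberrofuran V 3'-O-acetate 5',6-bis(triisopropylsilyl) ether, via bridged bicyclic lactone 16 (not isolated)
Conditions: 2,6-di-tert-butyl-4-methylpyridine (cat.), PhMe (1 M), sealed tube, 160 °C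
Reagents that add atoms: none
Why: Proposed new method: the electron-rich siloxyalkyne 15 should add across C3/C6 of the electron-poor pyranone 10 in an asynchronous inverse-demand (4+2) cycloaddition, its nucleophilic prenyl-bearing carbon attacking C6 while the silyloxy-bearing carbon closes on C3, and the 2-oxabicyclo[2.2.2]octadienone 16 should then lose CO2 irreversibly by retro-(4+2) cycloaddition and aromatise. The closest known reaction types are the Diels–Alder/retro-Diels–Alder reactions of 2-pyranones with alkynes and ynamines and the thermal benzannulations of siloxyalkynes, but this pairing is without precedent. Ring B is closed as a six-membered carbocycle by intermolecular two-bond annulation (C1'–C6' and C4'–C5'), the lactone bridge being only transient. No stereocentre survives, since both bridgehead centres of racemic 16 become sp2 on decarboxylation. The step needs regioselectivity (O3' and O5' meta, not para) and chemoselectivity for the alkyne over the two prenyl alkenes; the first should follow from polarity matching (ynol ether β-carbon as nucleophile, C6 as the δ-acceptor site of the lactone, C3 as the enol-acetate terminus), the second from the much higher HOMO of the ynol ether. The O4 acetate, unlike a silyl or alkyl ether, keeps the diene electron-poor, and the crowding at C1'–C6' is answered by excess alkyne at high concentration and temperature.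

**Step 8**
Reactants: 17 mulberrofuran V 3'-O-acetate 5',6-bis(triisopropylsilyl) ether
Product: 19 mulberrofuran V, via bis-silyl ether phenol 18 (not isolated)
Conditions: K2CO3 (cat.), degassed MeOH–THF, rt; then Bu4NF, 0 °C → rt; aq. NH4Cl
Reagents that add atoms: none
Why: methanolysis (transesterification) of the aryl acetate followed in the same flask by fluoride cleavage of both aryl silyl ethers, all under basic to neutral conditions that should leave the o-prenyl phenols uncyclised.

**Compound list**

1 | methyl acetoacetate | COC(=O)CC(C)=O | starting material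
2 | prenyl bromide (1-bromo-3-methylbut-2-ene) | CC(C)=CCBr | starting material
3 | sodium lithium dianion (dienolate) of methyl acetoacetate | C=C([O-])C=C([O-])OC.[Na+].[Li+] | intermediate (not isolated)
4 | methyl 7-methyl-3-oxooct-6-enoate | COC(=O)CC(=O)CCC=C(C)C | intermediate
5 | methyl 6-hydroxybenzofuran-2-carboxylate | COC(=O)c1cc2ccc(O)cc2o1 | starting material
6 | methyl 6-(triisopropylsilyloxy)benzofuran-2-carboxylate | COC(=O)c1cc2ccc(O[Si](C(C)C)(C(C)C)C(C)C)cc2o1 | intermediate
7 | dilithium dianion (dienolate, alkene geometry undefined) of methyl 7-methyl-3-oxooct-6-enoate | COC([O-])=CC([O-])=CCC=C(C)C.[Li+].[Li+] | intermediate (not isolated)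
8 | methyl 7-methyl-3-oxo-4-[6-(triisopropylsilyloxy)benzofuran-2-carbonyl]oct-6-enoate (racemic at C4, enolisable) | COC(=O)CC(=O)C(CC=C(C)C)C(=O)c1cc2ccc(O[Si](C(C)C)(C(C)C)C(C)C)cc2o1 | intermediate (not isolated)
9 | 4-hydroxy-5-(3-methylbut-2-enyl)-6-[6-(triisopropylsilyloxy)benzofuran-2-yl]-2H-pyran-2-one | O=C1C=C(O)C(CC=C(C)C)=C(c2cc3ccc(O[Si](C(C)C)(C(C)C)C(C)C)cc3o2)O1 | intermediate
10 | 4-acetoxy-5-(3-methylbut-2-enyl)-6-[6-(triisopropylsilyloxy)benzofuran-2-yl]-2H-pyran-2-one | O=C1C=C(OC(C)=O)C(CC=C(C)C)=C(c2cc3ccc(O[Si](C(C)C)(C(C)C)C(C)C)cc3o2)O1 | intermediate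
11 | 4-methylpent-3-enoic acid | CC(C)=CCC(=O)O | starting material
12 | ethyl 4-methylpent-3-enoate | CCOC(=O)CC=C(C)C | intermediate
13 | lithium 1,1-dibromo-5-methylhexa-1,4-dien-2-olate | CC(C)=CCC([O-])=C(Br)Br.[Li+] | intermediate (not isolated)
14 | lithium 5-methylhex-4-en-1-yn-1-olate | CC(C)=CCC#C[O-].[Li+] | intermediate (not isolated)
15 | triisopropyl(5-methylhex-4-en-1-ynyloxy)silane | CC(C)=CCC#CO[Si](C(C)C)(C(C)C)C(C)C | intermediate
16 | 5-acetoxy-6,7-bis(3-methylbut-2-enyl)-8-(triisopropylsilyloxy)-1-[6-(triisopropylsilyloxy)benzofuran-2-yl]-2-oxabicyclo[2.2.2]octa-5,7-dien-3-one (racemic; the two bridgehead centres are tied to each other by the bicycle) | O=C1OC2(c3cc4ccc(O[Si](C(C)C)(C(C)C)C(C)C)cc4o3)C(CC=C(C)C)=C(OC(C)=O)C1C(O[Si](C(C)C)(C(C)C)C(C)C)=C2CC=C(C)C | intermediate (not isolated)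
17 | mulberrofuran V 3'-O-acetate 5',6-bis(triisopropylsilyl) ether | CC(C)=CCc1c(OC(C)=O)cc(O[Si](C(C)C)(C(C)C)C(C)C)c(CC=C(C)C)c1-c1cc2ccc(O[Si](C(C)C)(C(C)C)C(C)C)cc2o1 | intermediate
18 | mulberrofuran V 5',6-bis(triisopropylsilyl) ether | CC(C)=CCc1c(O)cc(O[Si](C(C)C)(C(C)C)C(C)C)c(CC=C(C)C)c1-c1cc2ccc(O[Si](C(C)C)(C(C)C)C(C)C)cc2o1 | intermediate (not isolated)
19 | mulberrofuran V | CC(C)=CCc1c(O)cc(O)c(CC=C(C)C)c1-c1cc2ccc(O)cc2o1 | target

**Step count.** Total: 8 steps. Longest linear sequence: 5 steps (step 2 → 3 → 4 → 7 → 8; equally step 1 → 3 → 4 → 7 → 8).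

**Steps most likely to fail**

1. Step 7. The cycloaddition may not start before the siloxyalkyne is lost to thermal silyl migration (silylketene formation) or oligomerisation, because C6 is shielded by the benzofuranyl group and both prenyl groups converge on the new C1'–C6' bond. Competing (2+2) addition or acetyl transfer could also divert the partners. The fallback uses known chemistry and makes ring B by polyketide-type aldol condensation instead of cycloaddition; it sets out from 6 and 2 and comes back to the route at 19. Pentane-2,4-dione F1 would be deprotonated twice (LiN(iPr)2, THF) and alkylated at a terminal carbon with 2 to give 8-methylnon-7-ene-2,4-dione F2. Repeating the operation at the other terminus would give 2,12-dimethyltrideca-2,11-diene-6,8-dione F3. The dianion of F3, used in excess, would be acylated at a terminal α-carbon by 6 to give the triketone 9-methyl-2-(3-methylbut-2-enyl)-1-[6-(triisopropylsilyloxy)benzofuran-2-yl]dec-8-ene-1,3,5-trione F4. Aqueous KOH in MeOH at rt should then close ring B by intramolecular aldol attack of the C6 methylene on the C1 aryl ketone, with dehydration and enolisation, to give mulberrofuran V 6-O-triisopropylsilyl ether F5 (or 19 directly if the base also removes the silyl group). Bu4NF in THF would complete the conversion to 19.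

2. Step 3. Proton transfer from the tricarbonyl product to unreacted dianion, and slow attack of the hindered secondary carbanion on the deactivated heteroaryl ester, may stall the condensation; partial desilylation by liberated methoxide is a lesser concern. The fallback replaces the Claisen acylation by aldol addition and oxidation; it sets out from 6, uses dianion 7, and comes back at 8. i-Bu2AlH (CH2Cl2, −78 → 0 °C) would reduce 6 to [6-(triisopropylsilyloxy)benzofuran-2-yl]methanol F6, and MnO2 (CH2Cl2) would oxidise it to 6-(triisopropylsilyloxy)benzofuran-2-carbaldehyde F7. Dianion 7 should add to F7 at −78 °C (fast aldol addition, no proton-transfer problem) to give methyl 4-{hydroxy[6-(triisopropylsilyloxy)benzofuran-2-yl]methyl}-7-methyl-3-oxooct-6-enoate F8 as a diastereomer mixture of no consequence. Dess–Martin oxidation (NaHCO3, CH2Cl2) would convert F8 into diketoester 8, which is lactonised with DBU as in step 3.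

3. Step 6. The doubly activated α-CH2 of the β,γ-unsaturated ester may be deprotonated by LiCHBr2 or the amide base instead of undergoing carbonyl addition, with migration of the alkene into conjugation; silylation of the ynolate on carbon would give a silylketene. The fallback makes the ynolate by oxidation of an acetylide instead of ester homologation; it sets out from 2 and comes back at 14. Coupling of 2 with HC≡CMgBr (CuCl cat., THF) should give 5-methylhex-4-en-1-yne F9. Its lithium acetylide (n-BuLi, THF, −78 °C) would be oxidised with LiOOt-Bu (from t-BuOOH and LiN(SiMe3)2, −78 → 0 °C) to ynolate 14, which TIPSOTf silylates at −78 °C to 15.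

**Further compounds**

F1 | step 7 | pentane-2,4-dione (bought) | CC(=O)CC(C)=O
F2 | step 7 | 8-methylnon-7-ene-2,4-dione | CC(=O)CC(=O)CCC=C(C)C
F3 | step 7 | 2,12-dimethyltrideca-2,11-diene-6,8-dione | CC(C)=CCCC(=O)CC(=O)CCC=C(C)C
F4 | step 7 | 9-methyl-2-(3-methylbut-2-enyl)-1-[6-(triisopropylsilyloxy)benzofuran-2-yl]dec-8-ene-1,3,5-trione (racemic, enolisable) | CC(C)=CCCC(=O)CC(=O)C(CC=C(C)C)C(=O)c1cc2ccc(O[Si](C(C)C)(C(C)C)C(C)C)cc2o1
F5 | step 7 | mulberrofuran V 6-O-triisopropylsilyl ether | CC(C)=CCc1c(O)cc(O)c(CC=C(C)C)c1-c1cc2ccc(O[Si](C(C)C)(C(C)C)C(C)C)cc2o1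
F6 | step 3 | [6-(triisopropylsilyloxy)benzofuran-2-yl]methanol | OCc1cc2ccc(O[Si](C(C)C)(C(C)C)C(C)C)cc2o1
F7 | step 3 | 6-(triisopropylsilyloxy)benzofuran-2-carbaldehyde | O=Cc1cc2ccc(O[Si](C(C)C)(C(C)C)C(C)C)cc2o1
F8 | step 3 | methyl 4-{hydroxy[6-(triisopropylsilyloxy)benzofuran-2-yl]methyl}-7-methyl-3-oxooct-6-enoate (racemic diastereomer mixture) | COC(=O)CC(=O)C(CC=C(C)C)C(O)c1cc2ccc(O[Si](C(C)C)(C(C)C)C(C)C)cc2o1
F9 | step 6 | 5-methylhex-4-en-1-yne | CC(C)=CCC#C
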